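**Assumption:** the only stereocentre is C14 of the alkyl chain, read from the SMILES as (S); it is bought in as commercial (S)-(+)-1-bromo-2-methylbutane (≥98% ee) and never touched.

## Retrosynthetic overview

- The last operation is removal of a catechol acetonide; the catechol is masked because it would quench the radical step.
- The ester C1–O bond that joins the two halves is disconnected to a terminal alkene plus the protected acid, by a new anti-Markovnikov hydroacyloxylation.
- The alkene is disconnected at C12–C13 to (S)-2-methylbutyl Grignard (C5, chiral pool) and 12-bromododec-1-ene (C12), joined by a Cu-catalysed sp3–sp3 coupling.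
- The protected acid comes from ortho-lithiation and carboxylation of catechol acetonide.
- No ring is formed in the route: the benzene ring and the temporary dioxole ring are purchased.

## Route

**Step 1**
Reactants: 1, (S)-1-bromo-2-methylbutane; 2, 12-bromododec-1-ene
Product: 3, (S)-14-methylhexadec-1-ene
Conditions: 1, Mg, cat. I2, THF, 40 °C (gives the Grignard, 1.25 equiv); then 2, Li2CuCl4 (3 mol%), NMP (4 equiv), THF, −10 → 20 °C
Reagents that add atoms: none
Why: Kochi-type Cu-catalysed alkyl–alkyl Kumada coupling of a primary Grignard with a primary bromide, which tolerates the terminal alkene; the stereocentre is β to the C–Mg carbon and never part of a reacting bond, so (S) is carried over from 1.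

**Step 2**
Reactants: 4, 2,2-dimethyl-1,3-benzodioxole (catechol acetonide)
Product: 5, 2,2-dimethyl-1,3-benzodioxole-4-carboxylic acid
Conditions: n-BuLi, TMEDA, Et2O/hexane, 0 °C → rt; CO2, −78 °C → rt; cold aq. citric acid to pH 3
Reagents that add atoms: carbon dioxide, O=C=O
Why: Directed ortho-metalation at C4 (ortho to the ring oxygen) followed by carboxylation of the aryllithium; the acetonide has no acidic acetal H and survives the cold, mildly acidic work-up.

**Step 3 (new key step)**
Reactants: 3, (S)-14-methylhexadec-1-ene (1.0 equiv); 5, 2,2-dimethyl-1,3-benzodioxole-4-carboxylic acid (2.0 equiv)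
Product: 6, (S)-14-methylhexadecyl 2,2-dimethyl-1,3-benzodioxole-4-carboxylate
Conditions: 9-mesityl-3,6-di-tert-butyl-10-phenylacridinium BF4 (5 mol%), 2,4,6-triisopropylbenzenethiol (10 mol%), 2,6-lutidine (20 mol%), PhCF3/MeCN 4:1 (0.5 M), 450 nm LEDs, N2, rt
Reagents that add atoms: none
Why: Proposed new method: photoredox anti-Markovnikov hydroacyloxylation of an unactivated terminal alkene — the excited acridinium oxidises the carboxylate of 5 to an aroyloxy radical (decarboxylation of ArCO2• is slow), this electrophilic O-radical adds to the terminal CH2 of 3 to give the more stable secondary C2 radical, polarity-matched H-atom transfer from the aryl thiol gives 6, and the thiyl radical is reduced by the acridine radical and reprotonated by 5 to close a redox-neutral cycle; the 1,2-acyloxy shift to the Markovnikov isomer is contra-thermodynamic, no new stereocentre forms and C14 is remote; the closest known reaction types are acridinium/thiol anti-Markovnikov hydroacyloxylation of styrenes and trisubstituted alkenes (via alkene radical cations, which 1-alkenes cannot form) and aroyloxy-radical additions to unactivated alkenes in oxyimination and peroxide chemistry.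

**Step 4**
Reactants: 6, (S)-14-methylhexadecyl 2,2-dimethyl-1,3-benzodioxole-4-carboxylate
Product: 7, Gentiside C, (S)-14-methylhexadecyl 2,3-dihydroxybenzoate
Conditions: TFA/H2O (9:1), CH2Cl2, Ar, 0 °C → rt
Reagents that add atoms: none
Why: Acid-catalysed ketal hydrolysis releases the catechol and acetone; the primary alkyl benzoate and the unactivated C14 stereocentre are inert to TFA, and acidic, oxygen-free conditions protect the catechol from oxidation.

## Compound list

1 | (S)-1-bromo-2-methylbutane | CC[C@H](C)CBr | starting material
2 | 12-bromododec-1-ene | C=CCCCCCCCCCCBr | starting material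
3 | (S)-14-methylhexadec-1-ene | CC[C@H](C)CCCCCCCCCCCC=C | intermediate
4 | 2,2-dimethyl-1,3-benzodioxole | CC1(C)Oc2ccccc2O1 | starting material
5 | 2,2-dimethyl-1,3-benzodioxole-4-carboxylic acid | CC1(C)Oc2cccc(C(=O)O)c2O1 | intermediate
6 | (S)-14-methylhexadecyl 2,2-dimethyl-1,3-benzodioxole-4-carboxylate | CC[C@H](C)CCCCCCCCCCCCCOC(=O)c1cccc2OC(C)(C)Oc12 | intermediate
7 | Gentiside C, (S)-14-methylhexadecyl 2,3-dihydroxybenzoate | CC[C@H](C)CCCCCCCCCCCCCOC(=O)c1cccc(O)c1O | target

## Step count

Total steps: 4. Longest linear sequence: 3 (1 → 3 → 6 → 7, or 4 → 5 → 6 → 7).

## Three steps most likely to fail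

1. **Step 3 (proposed new hydroacyloxylation).** Risks are decarboxylation of the aroyloxy radical, H-abstraction from allylic or other C–H bonds (including minor erosion at C14–H), thiol-ene consumption of the co-catalyst and low quantum yield. Fallback with known chemistry: hydroborate 3 with 9-BBN and oxidise (NaOH/H2O2) to (S)-14-methylhexadecan-1-ol, then esterify with 5 using EDC/DMAP to reach 6.

2. **Step 4 (acetonide removal).** The ketal on an ester-deactivated catechol may cleave slowly, and the free catechol is air-sensitive. Fallback that avoids protection altogether: convert (S)-14-methylhexadecan-1-ol (from the fallback above) to its bromide (CBr4/PPh3), then O-alkylate the carboxylate of unprotected 2,3-dihydroxybenzoic acid (KHCO3, DMF, 60 °C) to give 7 directly.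

3. **Step 1 (Cu-catalysed alkyl–alkyl coupling).** Risks are sluggish formation of the β-branched Grignard, homocoupling or reduction, and difficult separation of 3 from hydrocarbon by-products. Fallback by sulfone alkylation: 1 + PhSO2Na gives (S)-2-methylbutyl phenyl sulfone; deprotonate with n-BuLi and alkylate with 2; remove the sulfone reductively (Mg/MeOH) to give 3. The polar intermediates are easy to purify and C14 is not epimerisable.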